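**Strategy.** In ring B (C5–C10) of the target the angular methyl on C10 lies para to the hydroxyisopropyl group on C7, the substitution pattern of a p-menthane. The limonene ring is therefore opened between the carbons that become C10 and C5 and forged again by an intramolecular Diels–Alder reaction. In one operation the (E)-enoate C1=C10 adds to the (E)-diene C2=C3–C4=C5, making C1–C2 and C5–C10, closing rings A and B, setting C1, C5 and C10 and leaving C3=C4 for the C4 carbinol. The precursor is an acyclic, geometrically pure triene ester (10) whose only stereocentre, C7, is the limonene carbon.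

Key step: step 7

Remark: eudesmane numbering is used for all ring compounds (C1 side chain, C4 ring carbinol, C5/C10 ring fusion, C7 three-carbon unit, benzylic carbon C1′); commercial (+)-limonene 1,2-oxide is taken to be the cis/trans mixture made from (R)-(+)-limonene, and both isomers converge in step 1.

Step 1
Reactants: 1 (+)-limonene 1,2-oxide
Product: 3 (3R)-6-oxo-3-(prop-1-en-2-yl)heptanal, via (4R)-limonene-1,2-diol 2 (not isolated)
Conditions: H5IO6 (1.2 equiv), THF/H2O, 0 °C → rt
Reagents that add atoms: water, O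
Why: Acid-catalysed epoxide hydrolysis and periodate glycol cleavage (Malaprade reaction) of diol 2 open the ring between the two former alkene carbons, both epoxide isomers give the same keto aldehyde, and neither the isopropenyl group nor the stereocentre (future C7) is touched.

Step 2
Reactants: 3 (3R)-6-oxo-3-(prop-1-en-2-yl)heptanal; 4 2-(triphenylphosphoranylidene)propanal
Product: 5 (2E,5R)-2-methyl-8-oxo-5-(prop-1-en-2-yl)non-2-enal
Conditions: toluene, 80 °C
Reagents that add atoms: 2-(triphenylphosphoranylidene)propanal (4), CC(C=O)=P(c1ccccc1)(c1ccccc1)c1ccccc1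
Why: Wittig olefination with a stabilised ylide reacts only at the aldehyde, leaves the methyl ketone alone, and gives the (E)-2-methyl enal under thermodynamic control.

Step 3
Reactants: 5 (2E,5R)-2-methyl-8-oxo-5-(prop-1-en-2-yl)non-2-enal
Product: 6 (5R,7E)-8-methyl-5-(prop-1-en-2-yl)deca-7,9-dien-2-one
Conditions: Ph3PCH3Br, KN(SiMe3)2 (1.05 equiv of ylide), THF, −78 → 0 °C
Reagents that add atoms: methyltriphenylphosphonium bromide, C[P+](c1ccccc1)(c1ccccc1)c1ccccc1.[Br-]
Why: Wittig methylenation with one equivalent of the non-stabilised ylide at low temperature is selective for the aldehyde over the enolisable methyl ketone and turns the enal into the terminal (E)-diene; any over-methylenated hydrocarbon is removed after step 4.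

Step 4
Reactants: 6 (5R,7E)-8-methyl-5-(prop-1-en-2-yl)deca-7,9-dien-2-one
Product: 7 methyl (6R,8E)-9-methyl-3-oxo-6-(prop-1-en-2-yl)undeca-8,10-dienoate
Conditions: NaH (2.5 equiv), (MeO)2CO, THF, reflux; then AcOH
Reagents that add atoms: dimethyl carbonate, COC(=O)OC
Why: Crossed Claisen-type carbomethoxylation of a methyl ketone acylates the methyl group (the less substituted β-keto ester enolate drives the equilibrium), so the former ketone methyl becomes C1 and the new ester carbon the future C1′.

Step 5
Reactants: 7 methyl (6R,8E)-9-methyl-3-oxo-6-(prop-1-en-2-yl)undeca-8,10-dienoate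
Product: 9 methyl (2Z,6R,8E)-3-[(diethoxyphosphoryl)oxy]-9-methyl-6-(prop-1-en-2-yl)undeca-2,8,10-trienoate, via chelated sodium enolate 8 (not isolated)
Conditions: NaH (1.1 equiv), Et2O, 0 °C; ClP(O)(OEt)2, 0 °C → rt
Reagents that add atoms: diethyl chlorophosphate, CCOP(=O)(Cl)OCC
Why: O-phosphorylation of the sodium enolate of a β-keto ester in ether goes through chelate 8, in which sodium bridges both oxygens, and this fixes the phosphate cis to the ester, giving the (Z)-enol phosphate.

Step 6
Reactants: 9 methyl (2Z,6R,8E)-3-[(diethoxyphosphoryl)oxy]-9-methyl-6-(prop-1-en-2-yl)undeca-2,8,10-trienoate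
Product: 10 methyl (2E,6R,8E)-3,9-dimethyl-6-(prop-1-en-2-yl)undeca-2,8,10-trienoate
Conditions: Me2CuLi (from CuI and MeLi, 3 equiv), Et2O, −78 → −45 °C; aq. NH4Cl
Reagents that add atoms: methyllithium, [Li]C (delivered as lithium dimethylcuprate, [Li+].C[Cu-]C)
Why: Cuprate substitution of the β-phosphoryloxy enoate replaces phosphate by methyl with retention of alkene geometry, so the new methyl (future C10–CH3) sits cis to the ester and the (2E)-enoate should be free of the (Z)-isomer that a direct olefination of ketone 6 would also produce.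

Step 7
Reactants: 10 methyl (2E,6R,8E)-3,9-dimethyl-6-(prop-1-en-2-yl)undeca-2,8,10-trienoate
Product: 11 methyl eudesma-3,11-diene-1β-carboxylate (trans-fused; 5α-H; 7β-isopropenyl; 10β-CH3), i.e. methyl (1R,4aS,6R,8aR)-4,8a-dimethyl-6-(prop-1-en-2-yl)-1,2,4a,5,6,7,8,8a-octahydronaphthalene-1-carboxylate
Conditions: EtAlCl2 (1.1 equiv), CH2Cl2, −20 → 23 °C; aq. NaHCO3
Reagents that add atoms: none
Why: A concerted but asynchronous [4+2] cycloaddition of the aluminium-complexed (E)-enoate C1=C10 to the s-cis (E)-diene C2=C3–C4=C5, in which the C5–C10 bond runs ahead and the charge developing at C4 is stabilised by its methyl group, so the diene polarity matches the β,β-disubstituted acceptor. The closest known reaction type is the alkylaluminium-halide-promoted intramolecular Diels–Alder reaction of undeca-2,8,10-trienoates (1,7,9-decatriene class) to trans-fused octalins. Ring A is the new cyclohexene made by the cycloaddition itself (bonds C1–C2 and C5–C10), and ring B closes at the same time as the four-carbon tether C6–C9 folds into a chair. C1 follows from the (E)-dienophile geometry (suprafacial addition keeps CO2Me cis to the C10 methyl, equatorial 1β), the trans relation of C5–H and C10–CH3 follows from the ester-endo orientation, and the absolute sense of C5 and C10 is relayed from C7, whose isopropenyl group stays equatorial on the chair tether. Two selectivities are required, endo rather than exo approach of the dienophile and attack on a single diene face; aluminium complexation of the ester strengthens the endo preference and lowers the temperature, and the equatorial preference at C7 selects the face. The alkylaluminium halide also scavenges protons, which protects the isopropenyl group and the diene, and C3=C4 emerges where the C4 carbinol is needed.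

Step 8
Reactants: 11 methyl eudesma-3,11-diene-1β-carboxylate
Product: 12 methyl 4α,11-dihydroxyeudesmane-1β-carboxylate
Conditions: Co(acac)2 (20 mol %), PhSiH3, O2 (1 atm), THF/i-PrOH, 0 °C → rt
Reagents that add atoms: dioxygen, O=O
Why: Mukaiyama hydration (Markovnikov hydrogen-atom transfer from a cobalt hydride) turns both alkenes into tertiary radicals that are oxygenated and reduced to alcohols in the same pot; C11 is not stereogenic, and at C4 oxygen should be taken up on the α face, anti to the axial 10β-methyl that shields the β face, giving the equatorial 4α-OH.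

Step 9
Reactants: 12 methyl 4α,11-dihydroxyeudesmane-1β-carboxylate
Product: 13 1β-(hydroxymethyl)eudesmane-4α,11-diol
Conditions: LiAlH4, THF, 0 °C → rt; H2O, aq. NaOH
Reagents that add atoms: none
Why: Hydride reduction of the ester to the primary alcohol, with no stereocentre touched.

Step 10
Reactants: 13 1β-(hydroxymethyl)eudesmane-4α,11-diol
Product: 14 4α,11-dihydroxyeudesmane-1β-carbaldehyde
Conditions: TEMPO (10 mol %), PhI(OAc)2 (1.1 equiv), CH2Cl2, rt
Reagents that add atoms: none
Why: Oxoammonium-mediated oxidation is selective for the primary alcohol, the tertiary alcohols cannot be oxidised, and the equatorial 1β-aldehyde is the more stable C1 epimer, so C1 is not at risk.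

Step 11
Reactants: 14 4α,11-dihydroxyeudesmane-1β-carbaldehyde; 15 1,3,5-trimethoxybenzene
Product: 17 1β-[hydroxy(2,4,6-trimethoxyphenyl)methyl]eudesmane-4α,11-diol (C1′ epimers), via 2,4,6-trimethoxyphenyllithium 16 (not isolated)
Conditions: 15 (4 equiv), n-BuLi (3.6 equiv), THF, 0 °C → rt; then 14, −78 → 0 °C; H2O
Reagents that add atoms: 1,3,5-trimethoxybenzene (15), COc1cc(OC)cc(OC)c1
Why: Ortho-lithiation of 15 between two methoxy groups gives aryllithium 16, two equivalents of which are spent on the hydroxyl groups before 1,2-addition to the aldehyde, and the configuration of the new carbinol carbon is irrelevant because step 12 erases it.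

Step 12
Reactants: 17 1β-[hydroxy(2,4,6-trimethoxyphenyl)methyl]eudesmane-4α,11-diol
Product: 19 (1′S)-1β-[3-methyl-1-(2,4,6-trimethoxyphenyl)but-3-en-1-yl]eudesmane-4α,11-diol, via trimethoxybenzylic cation 18 (not isolated)
Conditions: methallyltrimethylsilane (3 equiv), BF3·OEt2 (1.2 equiv), CH2Cl2, −78 °C; aq. NaHCO3
Reagents that add atoms: methallyltrimethylsilane, C=C(C)C[Si](C)(C)C
Why: Hosomi–Sakurai-type SN1 allylation in which the trimethoxyphenyl carbinol ionises at −78 °C while the tertiary alkyl carbinols stay intact, cation 18 adopts the rotamer with C1–H in the plane of the aryl ring (allylic 1,3-strain with the ortho-methoxy groups) and the allylsilane attacks the face turned away from the quaternary C10, which should set C1′ as (S) from either epimer of 17.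

Step 13
Reactants: 19 (1′S)-1β-[3-methyl-1-(2,4,6-trimethoxyphenyl)but-3-en-1-yl]eudesmane-4α,11-diol
Product: 20 (1′S)-1β-[3-methyl-1-(2,4,6-trimethoxyphenyl)butyl]eudesmane-4α,11-diol
Conditions: H2 (1 atm), Pd/C, EtOAc, rt
Reagents that add atoms: none
Why: Heterogeneous hydrogenation of the only alkene gives the isobutyl group without forming or touching a stereocentre.

Step 14
Reactants: 20 (1′S)-1β-[3-methyl-1-(2,4,6-trimethoxyphenyl)butyl]eudesmane-4α,11-diol
Product: 21 (1′S)-1β-[1-(3,5-dibromo-2,4,6-trimethoxyphenyl)-3-methylbutyl]eudesmane-4α,11-diol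
Conditions: NBS (2.1 equiv), MeCN, 0 °C → rt, dark
Reagents that add atoms: N-bromosuccinimide, O=C1CCC(=O)N1Br
Why: Electrophilic aromatic bromination of the trialkoxyarene at its only two free positions proceeds under neutral conditions that the tertiary alcohols tolerate, which a Lewis-acid formylation of the same ring would not.

Step 15
Reactants: 21 (1′S)-1β-[1-(3,5-dibromo-2,4,6-trimethoxyphenyl)-3-methylbutyl]eudesmane-4α,11-diol
Product: 23 (1′S)-1β-[1-(3,5-diformyl-2,4,6-trimethoxyphenyl)-3-methylbutyl]eudesmane-4α,11-diol, via aryl dilithium dialkoxide 22 (not isolated)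
Conditions: MeLi (2.2 equiv), THF, −78 °C; t-BuLi (4.4 equiv), −78 °C; DMF, −78 → 0 °C; 1 M HCl, 0 °C
Reagents that add atoms: N,N-dimethylformamide, CN(C)C=O
Why: After deprotonation of the two hydroxyl groups, double bromine–lithium exchange gives 22, in which each C–Li is chelated by two flanking methoxy groups, and Bouveault-type formylation with DMF installs both aldehydes.

Step 16
Reactants: 23 (1′S)-1β-[1-(3,5-diformyl-2,4,6-trimethoxyphenyl)-3-methylbutyl]eudesmane-4α,11-diol
Product: 24 target
Conditions: NaSEt (10 equiv), DMF, 120 °C; 1 M HCl, 0 °C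
Reagents that add atoms: none
Why: SN2 O-demethylation by thiolate works because every methoxy group is ortho or para to a formyl group that stabilises the departing phenoxide, and the basic conditions spare the tertiary alcohols and the non-acidic C1′ centre.

**Compound list**

1 | (+)-limonene 1,2-oxide, (4R), cis/trans mixture | CC(=C)[C@@H]1CCC2(C)OC2C1 | starting material
2 | (4R)-limonene-1,2-diol (not isolated) | CC(=C)[C@@H]1CCC(C)(O)C(O)C1 | intermediate
3 | (3R)-6-oxo-3-(prop-1-en-2-yl)heptanal | CC(=O)CC[C@@H](C(C)=C)CC=O | intermediate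
4 | 2-(triphenylphosphoranylidene)propanal | CC(C=O)=P(c1ccccc1)(c1ccccc1)c1ccccc1 | starting material
5 | (2E,5R)-2-methyl-8-oxo-5-(prop-1-en-2-yl)non-2-enal | CC(=O)CC[C@@H](C(C)=C)C/C=C(C)/C=O | intermediate
6 | (5R,7E)-8-methyl-5-(prop-1-en-2-yl)deca-7,9-dien-2-one | CC(=O)CC[C@@H](C(C)=C)C/C=C(C)/C=C | intermediate
7 | methyl (6R,8E)-9-methyl-3-oxo-6-(prop-1-en-2-yl)undeca-8,10-dienoate | COC(=O)CC(=O)CC[C@@H](C(C)=C)C/C=C(C)/C=C | intermediate
8 | chelated sodium (Z)-enolate of 7 (not isolated) | COC(=O)/C=C(\[O-])CC[C@@H](C(C)=C)C/C=C(C)/C=C.[Na+] | intermediate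
9 | methyl (2Z,6R,8E)-3-[(diethoxyphosphoryl)oxy]-9-methyl-6-(prop-1-en-2-yl)undeca-2,8,10-trienoate | COC(=O)/C=C(\OP(=O)(OCC)OCC)CC[C@@H](C(C)=C)C/C=C(C)/C=C | intermediate
10 | methyl (2E,6R,8E)-3,9-dimethyl-6-(prop-1-en-2-yl)undeca-2,8,10-trienoate | COC(=O)/C=C(\C)CC[C@@H](C(C)=C)C/C=C(C)/C=C | intermediate
11 | methyl eudesma-3,11-diene-1β-carboxylate (5α-H, 7β-isopropenyl, 10β-CH3) | COC(=O)[C@@H]1CC=C(C)[C@@H]2C[C@H](C(C)=C)CC[C@]21C | intermediate
12 | methyl 4α,11-dihydroxyeudesmane-1β-carboxylate | COC(=O)[C@@H]1CC[C@@](C)(O)[C@@H]2C[C@H](C(C)(C)O)CC[C@]21C | intermediate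
13 | 1β-(hydroxymethyl)eudesmane-4α,11-diol | OC[C@@H]1CC[C@@](C)(O)[C@@H]2C[C@H](C(C)(C)O)CC[C@]21C | intermediate
14 | 4α,11-dihydroxyeudesmane-1β-carbaldehyde | O=C[C@@H]1CC[C@@](C)(O)[C@@H]2C[C@H](C(C)(C)O)CC[C@]21C | intermediate
15 | 1,3,5-trimethoxybenzene | COc1cc(OC)cc(OC)c1 | starting material
16 | 2,4,6-trimethoxyphenyllithium (not isolated) | [Li]c1c(OC)cc(OC)cc1OC | intermediate
17 | 1β-[hydroxy(2,4,6-trimethoxyphenyl)methyl]eudesmane-4α,11-diol (C1′ epimers) | OC(c1c(OC)cc(OC)cc1OC)[C@@H]2CC[C@@](C)(O)[C@@H]3C[C@H](C(C)(C)O)CC[C@]32C | intermediate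
18 | trimethoxybenzylic cation from 17 (not isolated) | [CH+](c1c(OC)cc(OC)cc1OC)[C@@H]2CC[C@@](C)(O)[C@@H]3C[C@H](C(C)(C)O)CC[C@]32C | intermediate
19 | (1′S)-1β-[3-methyl-1-(2,4,6-trimethoxyphenyl)but-3-en-1-yl]eudesmane-4α,11-diol | C=C(C)C[C@H](c1c(OC)cc(OC)cc1OC)[C@@H]2CC[C@@](C)(O)[C@@H]3C[C@H](C(C)(C)O)CC[C@]32C | intermediate
20 | (1′S)-1β-[3-methyl-1-(2,4,6-trimethoxyphenyl)butyl]eudesmane-4α,11-diol | CC(C)C[C@H](c1c(OC)cc(OC)cc1OC)[C@@H]2CC[C@@](C)(O)[C@@H]3C[C@H](C(C)(C)O)CC[C@]32C | intermediate
21 | (1′S)-1β-[1-(3,5-dibromo-2,4,6-trimethoxyphenyl)-3-methylbutyl]eudesmane-4α,11-diol | CC(C)C[C@H](c1c(OC)c(Br)c(OC)c(Br)c1OC)[C@@H]2CC[C@@](C)(O)[C@@H]3C[C@H](C(C)(C)O)CC[C@]32C | intermediate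
22 | aryl dilithium dialkoxide from 21 (not isolated) | CC(C)C[C@H](c1c(OC)c([Li])c(OC)c([Li])c1OC)[C@@H]2CC[C@@](C)(O[Li])[C@@H]3C[C@H](C(C)(C)O[Li])CC[C@]32C | intermediate
23 | (1′S)-1β-[1-(3,5-diformyl-2,4,6-trimethoxyphenyl)-3-methylbutyl]eudesmane-4α,11-diol | CC(C)C[C@H](c1c(OC)c(C=O)c(OC)c(C=O)c1OC)[C@@H]2CC[C@@](C)(O)[C@@H]3C[C@H](C(C)(C)O)CC[C@]32C | intermediate
24 | target | CC(C)C[C@H](c1c(O)c(C=O)c(O)c(C=O)c1O)[C@@H]1CC[C@@](C)(O)[C@@H]2C[C@H](C(C)(C)O)CC[C@]21C | target

**Total step count:** 16. **Longest linear sequence:** 16 steps (1 → 24); arene 15 is used as purchased and lithiated in the flask.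

**Steps most likely to fail**

Step 7 (key step). The exo (cis-fused) mode or the other diene face may compete. The aluminium Lewis acid may also trigger cationic side reactions (ene-type closure of the isopropenyl group onto the activated enoate, oligomerisation of the diene) faster than the sluggish β,β-disubstituted dienophile cycloadds. The fallback sets out from 10 and returns at 11, and replaces the monodentate ester by a chelating imide. Saponification of 10 (LiOH, THF/MeOH/H2O) gives (2E,6R,8E)-3,9-dimethyl-6-(prop-1-en-2-yl)undeca-2,8,10-trienoic acid F1. Pivaloyl chloride/Et3N converts it into the mixed pivalic anhydride F2, which acylates lithiated oxazolidin-2-one to give the N-trienoyl oxazolidinone F3. With Me2AlCl (1.4 equiv, CH2Cl2, −30 °C) the two-point-bound aluminium chelate should undergo the same intramolecular Diels–Alder reaction well below the temperature the ester needs, with the strong endo preference of such imides, giving the cycloadduct imide F4. MeOMgBr in MeOH/CH2Cl2 at 0 °C then transesterifies F4 to 11.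

Step 12. The cation may be captured on the undesired face or lose H-1 in an E1 process, and the free tertiary hydroxyl groups may sequester the Lewis acid or ionise. The fallback sets out from 11 and returns at 19: the ionisation is run before the tertiary carbinols exist, with a carbonyl-bearing nucleophile so that no third alkene is created. LiAlH4 reduces 11 to (eudesma-3,11-dien-1β-yl)methanol F5, and TEMPO/PhI(OAc)2 gives eudesma-3,11-diene-1β-carbaldehyde F6. Addition of 16 gives the diene carbinol F7. BF3·OEt2 with 2-(trimethylsilyloxy)propene at −78 °C (Mukaiyama-type SN1 alkylation, same facial model as in step 12) gives the methyl ketone F8. Mukaiyama hydration under the conditions of step 8 gives the diol ketone F9, and Wittig methylenation with excess Ph3P=CH2 delivers 19.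

Step 8. Oxygen may be captured by the C4 radical on the β face, giving the C4 epimer, and hydrogen-atom transfer to the trisubstituted C3=C4 alkene may be slow. The fallback sets out from 11 and returns at 13. mCPBA (2.2 equiv, NaHCO3, CH2Cl2, 0 °C) epoxidises C3=C4 from the α face, anti to the axial 10β-methyl, and also the isopropenyl group, whose new centre is lost later, giving methyl 3α,4α:11,12-diepoxyeudesmane-1β-carboxylate F10. LiAlH4 in refluxing THF then delivers hydride to the less substituted carbons C3 and C12 and reduces the ester in the same operation, so the C4–O bond set in the epoxidation is kept and triol 13 results.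

**Further compounds**

F1 | step 7 | (2E,6R,8E)-3,9-dimethyl-6-(prop-1-en-2-yl)undeca-2,8,10-trienoic acid | OC(=O)/C=C(\C)CC[C@@H](C(C)=C)C/C=C(C)/C=C
F2 | step 7 | mixed pivalic anhydride of F1 | CC(C)(C)C(=O)OC(=O)/C=C(\C)CC[C@@H](C(C)=C)C/C=C(C)/C=C
F3 | step 7 | 3-[(2E,6R,8E)-3,9-dimethyl-6-(prop-1-en-2-yl)undeca-2,8,10-trienoyl]oxazolidin-2-one | O=C1OCCN1C(=O)/C=C(\C)CC[C@@H](C(C)=C)C/C=C(C)/C=C
F4 | step 7 | 3-(eudesma-3,11-diene-1β-carbonyl)oxazolidin-2-one | O=C1OCCN1C(=O)[C@@H]2CC=C(C)[C@@H]3C[C@H](C(C)=C)CC[C@]32C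
F5 | step 12 | (eudesma-3,11-dien-1β-yl)methanol | OC[C@@H]1CC=C(C)[C@@H]2C[C@H](C(C)=C)CC[C@]21C
F6 | step 12 | eudesma-3,11-diene-1β-carbaldehyde | O=C[C@@H]1CC=C(C)[C@@H]2C[C@H](C(C)=C)CC[C@]21C
F7 | step 12 | (eudesma-3,11-dien-1β-yl)(2,4,6-trimethoxyphenyl)methanol (C1′ epimers) | OC(c1c(OC)cc(OC)cc1OC)[C@@H]2CC=C(C)[C@@H]3C[C@H](C(C)=C)CC[C@]32C
F8 | step 12 | (4S)-4-(eudesma-3,11-dien-1β-yl)-4-(2,4,6-trimethoxyphenyl)butan-2-one | CC(=O)C[C@H](c1c(OC)cc(OC)cc1OC)[C@@H]2CC=C(C)[C@@H]3C[C@H](C(C)=C)CC[C@]32C
F9 | step 12 | (4S)-4-(4α,11-dihydroxyeudesman-1β-yl)-4-(2,4,6-trimethoxyphenyl)butan-2-one | CC(=O)C[C@H](c1c(OC)cc(OC)cc1OC)[C@@H]2CC[C@@](C)(O)[C@@H]3C[C@H](C(C)(C)O)CC[C@]32C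
F10 | step 8 | methyl 3α,4α:11,12-diepoxyeudesmane-1β-carboxylate (C11 epimers) | COC(=O)[C@@H]1C[C@H]2O[C@@]2(C)[C@@H]3C[C@H](C4(C)CO4)CC[C@]31C
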